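**Strategy.** Both menthenyl rings are disconnected across C1'–C6' and C4'–C5' (C1' = aryl-bearing, C6' = isopropyl-bearing carbon). The pair of 1-aryl-3-methyl-6-isopropylcyclohex-2-ene units is an ortho/para Diels–Alder retron present twice on one arene. It should arise in a twofold catalytic enantioselective Diels–Alder reaction of a flat, achiral bis[(E)-3-methylbutadienyl]phloroglucinol tris-MOM ether with 2-isopropylacrolein. This one operation closes both rings, fixes the position of the ring alkene and methyl group, and sets all four stereocentres, with formyl cis and isopropyl trans to the arene. Stereoretentive rhodium decarbonylation then exchanges CHO for H, and late acylation and deprotection complete the chalcone.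

Key step: step 5

Remark on locants: in each menthenyl ring C1' is bonded to the arene, C2'=C3' carries the methyl group at C3', and C6' carries the isopropyl group.

Assumption (sense of induction): by the accepted binding model of the protonated oxazaborolidine (formyl C–H···O contact, s-trans enal lying over the neighbouring phenyl group), the (R)-catalyst leaves the Re face of C-α of 2 open. Should the sense be the reverse, the (S)-catalyst is used and nothing else changes.

Step 1
Reactants: 1 3-methylbutanal (isovaleraldehyde)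
Product: 2 3-methyl-2-methylidenebutanal (2-isopropylacrolein)
Conditions: 37% aq. CH2O, pyrrolidine (10 mol %), EtCO2H (10 mol %), i-PrOH, 45 °C
Reagents that add atoms: formaldehyde, C=O
Why: Amine-catalysed Mannich condensation (α-methylenation of an aldehyde), in which the enamine of 1 adds to formaldehyde and the β-amino aldehyde eliminates the amine; no stereocentre is formed.

Step 2
Reactants: 3 benzene-1,3,5-triol (phloroglucinol)
Product: 5 2,4,6-trihydroxybenzene-1,3-dicarbaldehyde, via bis(iminium) salt 4 (not isolated)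
Conditions: POCl3 (2.2 equiv), DMF, 1,4-dioxane, 0 → 25 °C; then H2O, 25 °C
Reagents that add atoms: N,N-dimethylformamide, CN(C)C=O; water, O
Why: Vilsmeier–Haack formylation of the very electron-rich ring should stop after two substitutions because the two iminium groups deactivate the last position, and hydrolysis then gives the dialdehyde; no stereocentre is formed.

Step 3
Reactants: 5 2,4,6-trihydroxybenzene-1,3-dicarbaldehyde
Product: 6 2,4,6-tris(methoxymethoxy)benzene-1,3-dicarbaldehyde
Conditions: NaH (3.6 equiv), MOMCl (3.6 equiv), DMF, 0 → 25 °C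
Reagents that add atoms: chloromethyl methyl ether (MOMCl), COCCl
Why: Williamson-type O-alkylation of the three phenoxides with the hard α-chloro ether gives acetals that tolerate organolithium, Lewis-acid and Rh(I) conditions and later direct the ring lithiation.

Step 4
Reactants: 6 2,4,6-tris(methoxymethoxy)benzene-1,3-dicarbaldehyde; 7 diethyl (2-methylprop-2-en-1-yl)phosphonate
Product: 9 1,3,5-tris(methoxymethoxy)-2,4-bis[(1E)-3-methylbuta-1,3-dien-1-yl]benzene, via lithiated phosphonate 8 (not isolated)
Conditions: 7 (2.6 equiv), n-BuLi (2.5 equiv), THF/DMPU, −78 °C; then 6, −78 → 25 °C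
Reagents that add atoms: none
Why: Twofold Horner–Wadsworth–Emmons olefination in which the allylic phosphonate anion reacts at its α-carbon and the reversible addition/elimination should deliver the (E)-configured aryl dienes; no stereocentre is formed.

Step 5
Reactants: 9 1,3,5-tris(methoxymethoxy)-2,4-bis[(1E)-3-methylbuta-1,3-dien-1-yl]benzene; 2 3-methyl-2-methylidenebutanal
Product: 10 (1S,1'S,2R,2'R)-2,2'-[2,4,6-tris(methoxymethoxy)-1,3-phenylene]bis[4-methyl-1-(propan-2-yl)cyclohex-3-ene-1-carbaldehyde] (in each ring CHO cis and isopropyl trans to the arene)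
Conditions: 2 (3 equiv), (R)-o-tolyl-oxazaborolidine·HNTf2 (from (R)-α,α-diphenylprolinol, 40 mol %), CH2Cl2, −78 → −40 °C
Reagents that add atoms: none
Why: The cationic oxazaborolidinium binds the formyl oxygen of s-trans 2, and each dienyl arm of 9 should add in a concerted but asynchronous [4+2] cycloaddition in which the C4'–C5' bond (free diene terminus to the enal β-carbon) leads and the congested C1'–C6' bond follows; the closest known reaction type is the oxazaborolidinium-catalysed enantioselective Diels–Alder reaction of α-substituted acroleins with acyclic 1,3-dienes. Each cyclohexene ring is closed by an intermolecular suprafacial [4πs+2πs] cycloaddition, and the two events are independent. The regiochemistry required puts the formyl-bearing carbon next to the aryl-bearing carbon and para to the methyl-bearing carbon, and both diene substituents (1-aryl and 3-methyl) direct to this one isomer. The quaternary centre C6' is set by the catalyst, which shields one face of the bound enal so that the diene adds to the Re face of C-α; C1' is relayed from it by the endo (formyl-under-diene) transition state of the (E)-diene, which places CHO cis and the exo isopropyl trans to the arene and also keeps the bulky isopropyl away from the 2,6-dioxygenated ring. Because the two events are independent, a wrong-sense event should end up mainly in a separable meso diastereomer, so the homochiral product 10 is enriched.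

Step 6
Reactants: 10 (1S,1'S,2R,2'R)-2,2'-[2,4,6-tris(methoxymethoxy)-1,3-phenylene]bis[4-methyl-1-(propan-2-yl)cyclohex-3-ene-1-carbaldehyde]
Product: 11 1,3,5-tris(methoxymethoxy)-2,4-bis[(1R,6R)-3-methyl-6-(propan-2-yl)cyclohex-2-en-1-yl]benzene
Conditions: RhCl(PPh3)3 (2.4 equiv), PhCN, 140 °C
Reagents that add atoms: none
Why: Tsuji–Wilkinson decarbonylation (oxidative addition of the formyl C–H, CO de-insertion, C–H reductive elimination) is known to proceed with retention at α-quaternary carbons, so H should take the place of CHO cis to the arene and C6' becomes the (R)-configured C–H centre with isopropyl trans to the aryl group.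

Step 7
Reactants: 11 1,3,5-tris(methoxymethoxy)-2,4-bis[(1R,6R)-3-methyl-6-(propan-2-yl)cyclohex-2-en-1-yl]benzene; 12 (2E)-N-methoxy-N-methyl-3-phenylprop-2-enamide
Product: 14 (2E)-1-{2,4,6-tris(methoxymethoxy)-3,5-bis[(1R,6R)-3-methyl-6-(propan-2-yl)cyclohex-2-en-1-yl]phenyl}-3-phenylprop-2-en-1-one, via aryllithium 13 (not isolated)
Conditions: n-BuLi (1.2 equiv), THF, 0 °C; then 12, −78 → 0 °C; then H2O
Reagents that add atoms: none
Why: Directed ortho-metalation at the only aromatic C–H, flanked by two MOM ethers, followed by Weinreb ketone synthesis, in which the hard aryllithium adds 1,2 and the chelated tetrahedral adduct prevents over-addition; the stereocentres are not touched.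

Step 8
Reactants: 14 (2E)-1-{2,4,6-tris(methoxymethoxy)-3,5-bis[(1R,6R)-3-methyl-6-(propan-2-yl)cyclohex-2-en-1-yl]phenyl}-3-phenylprop-2-en-1-one
Product: 15 neolinderachalcone, (2E)-1-{2,4,6-trihydroxy-3,5-bis[(1R,6R)-3-methyl-6-(propan-2-yl)cyclohex-2-en-1-yl]phenyl}-3-phenylprop-2-en-1-one
Conditions: aq. HCl (3 M), MeOH, 25 °C
Reagents that add atoms: none
Why: Acid-catalysed acetal exchange of the three aryl MOM ethers with methanol, a deprotection used on prenylated 2'-hydroxychalcones, should proceed under conditions mild enough to spare the trisubstituted alkenes and the enone; no stereocentre is involved.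

**Compound list**

1 | 3-methylbutanal (isovaleraldehyde) | CC(C)CC=O | starting material
2 | 3-methyl-2-methylidenebutanal (2-isopropylacrolein) | CC(C)C(=C)C=O | intermediate
3 | benzene-1,3,5-triol (phloroglucinol) | Oc1cc(O)cc(O)c1 | starting material
4 | bis(iminium) salt, 2,4-bis[(dimethyliminio)methyl]benzene-1,3,5-triol bis(dichlorophosphate) | C[N+](C)=Cc1c(O)cc(O)c(C=[N+](C)C)c1O.[O-]P(=O)(Cl)Cl.[O-]P(=O)(Cl)Cl | intermediate
5 | 2,4,6-trihydroxybenzene-1,3-dicarbaldehyde | O=Cc1c(O)cc(O)c(C=O)c1O | intermediate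
6 | 2,4,6-tris(methoxymethoxy)benzene-1,3-dicarbaldehyde | COCOc1cc(OCOC)c(C=O)c(OCOC)c1C=O | intermediate
7 | diethyl (2-methylprop-2-en-1-yl)phosphonate | CCOP(=O)(CC(C)=C)OCC | starting material
8 | lithiated phosphonate (α-lithio derivative of 7) | [Li+].CCOP(=O)([CH-]C(C)=C)OCC | intermediate
9 | 1,3,5-tris(methoxymethoxy)-2,4-bis[(1E)-3-methylbuta-1,3-dien-1-yl]benzene | COCOc1cc(OCOC)c(/C=C/C(C)=C)c(OCOC)c1/C=C/C(C)=C | intermediate
10 | (1S,1'S,2R,2'R)-2,2'-[2,4,6-tris(methoxymethoxy)-1,3-phenylene]bis[4-methyl-1-(propan-2-yl)cyclohex-3-ene-1-carbaldehyde] | COCOc1cc(OCOC)c([C@H]2C=C(C)CC[C@]2(C=O)C(C)C)c(OCOC)c1[C@H]3C=C(C)CC[C@]3(C=O)C(C)C | intermediate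
11 | 1,3,5-tris(methoxymethoxy)-2,4-bis[(1R,6R)-3-methyl-6-(propan-2-yl)cyclohex-2-en-1-yl]benzene | COCOc1cc(OCOC)c([C@H]2C=C(C)CC[C@@H]2C(C)C)c(OCOC)c1[C@H]3C=C(C)CC[C@@H]3C(C)C | intermediate
12 | (2E)-N-methoxy-N-methyl-3-phenylprop-2-enamide | CON(C)C(=O)/C=C/c1ccccc1 | starting material
13 | aryllithium, {2,4,6-tris(methoxymethoxy)-3,5-bis[(1R,6R)-3-methyl-6-(propan-2-yl)cyclohex-2-en-1-yl]phenyl}lithium | [Li]c1c(OCOC)c([C@H]2C=C(C)CC[C@@H]2C(C)C)c(OCOC)c([C@H]3C=C(C)CC[C@@H]3C(C)C)c1OCOC | intermediate
14 | (2E)-1-{2,4,6-tris(methoxymethoxy)-3,5-bis[(1R,6R)-3-methyl-6-(propan-2-yl)cyclohex-2-en-1-yl]phenyl}-3-phenylprop-2-en-1-one | COCOc1c(C(=O)/C=C/c4ccccc4)c(OCOC)c([C@H]2C=C(C)CC[C@@H]2C(C)C)c(OCOC)c1[C@H]3C=C(C)CC[C@@H]3C(C)C | intermediate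
15 | neolinderachalcone | CC1=C[C@H](c2c(O)c(C(=O)/C=C/c3ccccc3)c(O)c([C@H]3C=C(C)CC[C@@H]3C(C)C)c2O)[C@@H](C(C)C)CC1 | target

**Total step count:** 8. **Longest linear sequence:** 7 (steps 2–8, from phloroglucinol).

**Steps most likely to fail**

Step 5 (key step). The trioxygenated arene may stabilise a benzylic/allylic cation so well that bond formation becomes stepwise, and the endo relay and the facial control, both defined for the concerted path, would then be lost. The free aromatic position or a diene terminus may also add to the activated enal in a Friedel–Crafts/Michael sense, and the doubly hindered C1'–C6' bond may close too slowly. The fallback gives up ring construction and forms the aryl–C1' bonds instead. It sets out from 3: acid-catalysed twofold Friedel–Crafts allylation of phloroglucinol with (R)-(−)-α-phellandrene (p-TsOH, CH2Cl2, 0 → 25 °C), in which the arene attacks the allyl cation anti to the isopropyl group, should give 2,4-bis[(1R,6R)-3-methyl-6-(propan-2-yl)cyclohex-2-en-1-yl]benzene-1,3,5-triol F1. Treatment of F1 with NaH and MOMCl in DMF then returns to the route at 11.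

Step 6. Oxidative addition into the two neopentyl-type formyl groups may be sluggish, and the tertiary alkyl–rhodium hydride may undergo β-hydride elimination to alkenes instead of C–H reductive elimination. The fallback avoids the quaternary aldehyde and sets C6' by thermodynamic epimerisation. It sets out from 9:
- Endo Diels–Alder reaction with 3-acryloyl-1,3-oxazolidin-2-one, catalysed by [Cu((R,R)-t-Bu-box)](SbF6)2 in CH2Cl2 (the square-planar chelate exposes the Si face of C-α), should give the cis bis-imide 3,3'-{[2,4,6-tris(methoxymethoxy)-1,3-phenylene]bis[(1R,2S)-4-methylcyclohex-3-ene-2,1-diylcarbonyl]}bis(1,3-oxazolidin-2-one) F2.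
- NaOMe in MeOH cleaves the imide and epimerises C-α to the trans diester dimethyl (1S,1'S,2S,2'S)-2,2'-[2,4,6-tris(methoxymethoxy)-1,3-phenylene]bis(4-methylcyclohex-3-ene-1-carboxylate) F3.
- Excess MeMgBr in THF gives the bis(tertiary alcohol) 2,2'-{[2,4,6-tris(methoxymethoxy)-1,3-phenylene]bis[(1S,2S)-4-methylcyclohex-3-ene-2,1-diyl]}di(propan-2-ol) F4.
- Dehydration towards the methyl groups with SOCl2 in pyridine at 0 °C gives 1,3,5-tris(methoxymethoxy)-2,4-bis[(1S,6S)-3-methyl-6-(prop-1-en-2-yl)cyclohex-2-en-1-yl]benzene F5.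
- Hydrogenation of only the 1,1-disubstituted alkenes (H2, cat. RhCl(PPh3)3, benzene) returns to the route at 11.

Step 8. While the acetals are cleaved, a freed 2'-hydroxyl group may add to the enone (flavanone formation), methanol or chloride may add to it, and a phenol may add to a protonated ring alkene. The fallback moves the acetal cleavage to a stage without enone and ends with a base-mediated step. It sets out from 11: lithiation as in step 7 (aryllithium 13) and quenching with N-methoxy-N-methylacetamide should give 1-{2,4,6-tris(methoxymethoxy)-3,5-bis[(1R,6R)-3-methyl-6-(propan-2-yl)cyclohex-2-en-1-yl]phenyl}ethan-1-one F6. Cleavage with aq. HCl in MeOH gives 1-{2,4,6-trihydroxy-3,5-bis[(1R,6R)-3-methyl-6-(propan-2-yl)cyclohex-2-en-1-yl]phenyl}ethan-1-one F7. Claisen–Schmidt condensation of F7 with benzaldehyde (KOH, EtOH/H2O, 25 °C) returns to the route at 15.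

**Further compounds**

F1 | step 5 | 2,4-bis[(1R,6R)-3-methyl-6-(propan-2-yl)cyclohex-2-en-1-yl]benzene-1,3,5-triol | Oc1cc(O)c([C@H]2C=C(C)CC[C@@H]2C(C)C)c(O)c1[C@H]3C=C(C)CC[C@@H]3C(C)C
F2 | step 6 | 3,3'-{[2,4,6-tris(methoxymethoxy)-1,3-phenylene]bis[(1R,2S)-4-methylcyclohex-3-ene-2,1-diylcarbonyl]}bis(1,3-oxazolidin-2-one) | COCOc1cc(OCOC)c([C@H]2C=C(C)CC[C@H]2C(=O)N4CCOC4=O)c(OCOC)c1[C@H]3C=C(C)CC[C@H]3C(=O)N5CCOC5=O
F3 | step 6 | dimethyl (1S,1'S,2S,2'S)-2,2'-[2,4,6-tris(methoxymethoxy)-1,3-phenylene]bis(4-methylcyclohex-3-ene-1-carboxylate) | COCOc1cc(OCOC)c([C@H]2C=C(C)CC[C@@H]2C(=O)OC)c(OCOC)c1[C@H]3C=C(C)CC[C@@H]3C(=O)OC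
F4 | step 6 | 2,2'-{[2,4,6-tris(methoxymethoxy)-1,3-phenylene]bis[(1S,2S)-4-methylcyclohex-3-ene-2,1-diyl]}di(propan-2-ol) | COCOc1cc(OCOC)c([C@H]2C=C(C)CC[C@@H]2C(C)(C)O)c(OCOC)c1[C@H]3C=C(C)CC[C@@H]3C(C)(C)O
F5 | step 6 | 1,3,5-tris(methoxymethoxy)-2,4-bis[(1S,6S)-3-methyl-6-(prop-1-en-2-yl)cyclohex-2-en-1-yl]benzene | COCOc1cc(OCOC)c([C@H]2C=C(C)CC[C@@H]2C(C)=C)c(OCOC)c1[C@H]3C=C(C)CC[C@@H]3C(C)=C
F6 | step 8 | 1-{2,4,6-tris(methoxymethoxy)-3,5-bis[(1R,6R)-3-methyl-6-(propan-2-yl)cyclohex-2-en-1-yl]phenyl}ethan-1-one | CC(=O)c1c(OCOC)c([C@H]2C=C(C)CC[C@@H]2C(C)C)c(OCOC)c([C@H]3C=C(C)CC[C@@H]3C(C)C)c1OCOC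
F7 | step 8 | 1-{2,4,6-trihydroxy-3,5-bis[(1R,6R)-3-methyl-6-(propan-2-yl)cyclohex-2-en-1-yl]phenyl}ethan-1-one | CC(=O)c1c(O)c([C@H]2C=C(C)CC[C@@H]2C(C)C)c(O)c([C@H]3C=C(C)CC[C@@H]3C(C)C)c1O
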